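**Remark on the chemistry (assumption).** The SMILES is read as written: the dihydrobenzofuran is 2,3-cis, (2S,3S), and the furofuran is the exo,exo (1′R,2′S,5′R,6′S) isomer. The route is built for exactly this isomer. Dihydrobenzofuran atoms are O1, C2, C3, C3a–C7a; furofuran atoms carry primes (C1′, C2′, O3′, C4′, C5′, C6′, O7′, C8′). Ring A is the tetrahydrofuran containing O3′, ring B the one containing O7′.

## Analysis of the target

The target is a sesquilignan built from two units. One is a cis-fused 3,7-dioxabicyclo[3.3.0]octane (furofuran) whose C6′ carries a 4-hydroxy-3,5-dimethoxyphenyl group. Its C2′ is bonded to C5 of a 7-methoxy-2,3-dihydrobenzofuran that carries a 4-hydroxy-3-methoxyphenyl group at C2 and CH2OH at C3. The furofuran has four contiguous stereocentres, (1′R,2′S,5′R,6′S), with both aryl groups on the convex face. The dihydrobenzofuran has two, (2S,3S), with the C2 aryl group and the C3 hydroxymethyl group cis, which is the less stable arrangement. An arene separates the two stereochemical units, so neither can relay its configuration to the other; each needs absolute control, and any lapse gives a diastereomer. Three benzylic C–O bonds (C2–O1, C2′–O3′, C6′–O7′) sit para to oxygen; once the phenols are free they ionise under acid and scramble cis to trans and exo to endo. The synthesis is hard because the cis ring cannot be reached by equilibration, and because the two phenolic rings of the furofuran must be told apart, one of them becoming part of the dihydrobenzofuran. The strategy rests on one feature: C3 carries CH2OH and is bonded to the arene carbon C3a, ortho to O1. That is the pattern left when an aryl anion at C3a opens a terminal epoxide at its internal carbon.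

## Retrosynthetic reasoning

**27 to 26.** Only the two phenolic O–benzyl bonds are cut. The phenols are unveiled last because free phenols para to the benzylic ethers make those ethers labile. Hydrogenolysis is neutral and is the only operation the cis ring has to survive.

**26 to 24 (through 25).** The C3–C3a bond is cut. It is the one bond of the five-membered ring that can be formed stereospecifically at C3 without touching C2: an aryl anion at C3a attacks the internal carbon of a terminal epoxide with inversion, and the CH2OH group is released unprotected. Cutting C2–O1 instead would mean substitution at an ionisable benzylic carbon during ring closure. Cutting C2–C3 would lead to methods that favour the trans ring or need catalyst control. Forward, the aryllithium 25 must form faster than anything else happens to 24, and it must choose the internal epoxide carbon (five-membered ring) over the terminal one (six-membered ring).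

**24 to 19 and 23.** The O1–C2 aryl ether bond is cut. This joins the two halves convergently. The phenol 19 attacks the carbinol carbon of 23 with inversion in a Mitsunobu etherification. The inversion is needed: kinetic resolution gives the erythro epoxy alcohol 23, and the cis ring needs the threo ether 24.

**23 to 22, 21 and 20.** The epoxide oxygen is removed and the racemate accepted: a Sharpless kinetic resolution of allylic alcohol 22 sets both stereocentres of 23 in one operation. Alcohol 22 comes from aldehyde 21 by vinyl addition, and 21 from vanillin 20 by benzylation.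

**19 to 17 (through 18).** The O3′–C4′ bond of ring A and the aryl O–Si bond are cut. The C2′–O3′ bond is kept, so the C2′ configuration is carried into the ring with retention: the C2′ oxygen displaces a sulfonate on C4′. Fluoride frees that oxygen and the phenol in the same operation.

**17 to 16.** The C6′–O7′ bond of ring B is cut. Forward, the syringyl-type benzylic alcohol ionises and the C8′ hydroxyl captures the cation. Both carbinol epimers of 16 converge on one product. Ring B is closed first, as a monocycle, where the aryl group clearly prefers to sit trans to its neighbours; in the finished bicycle exo and endo isomers are much closer in energy.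

**16 to 15, then 11 and 13.** The C5′–C6′ bond is cut (aldol). Lactone 11 holds C4′ and C8′ in its ring, so aldehyde 13 enters trans to the C1′ substituent. That sets C5′ relative to C1′.

**11 to 10, 9, 8, then 6 and 2; 6 to 3 and 4; 2 to 1; 13 to 12.** The C1′–C2′ bond is cut (Evans syn aldol between imide 6 and aldehyde 2). It sets C1′ and C2′ together from the auxiliary 4. The bromo-substituted ring is placed here for two reasons. Its benzylic position ionises least readily, so the stereocentre and its silyl ether survive the later acid steps. And bromine from 1 gives the position of the future C3a without any regioselective halogenation.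

## Alternatives that were turned down

**Alternative 1: double benzylic oxidation of a dibenzylbutanediol.** The disconnection cuts both benzylic C–O bonds of the furofuran and leads back to the acyclic diol A2. Forward, a quinone oxidant takes each para-hydroxybenzyl position to a quinone methide, which the hydroxymethyl group on the neighbouring stereocentre captures, closing both rings to (+)-medioresinol A1.
- For it: one operation makes two rings and two stereocentres, and the two carbon stereocentres of A2 are accessible by established asymmetric chemistry. In step count for the bicycle it is clearly stronger than the ten steps spent here on 19.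
- Against it: A1 has two free, undifferentiated phenols and no handle ortho to the guaiacyl oxygen. The dihydrobenzofuran, the hard part of the target, is still unbuilt. Attaching it would need regioselective functionalisation of a very electron-rich diphenol, or an oxidative phenol coupling, which delivers the trans ring. Exo selectivity rests only on kinetic capture of the quinone methides.
- Comparison: the chosen plan gives up the short furofuran synthesis. In return the bromine and the phenol differentiation are in place from compound 1, and the cis ring is made by a stereospecific step.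

**Alternative 2: three-component conjugate addition–aldol on a chiral butenolide.** The disconnection cuts C5′–C6′ and C1′–C2′ on either side of a four-carbon lactone. Forward, the lithiated dithiane A6 adds to the β-carbon of the (5R)-menthyloxybutenolide A5 anti to the alkoxy group, and the enolate is trapped by aldehyde A4, giving lactone A3 with every carbon of the target.
- For it: maximal convergence; the acetal centre dictates the trans,trans arrangement. Its furofuran assembly is shorter and more convergent than the one used here.
- Against it: A4 must already contain the cis-dihydrobenzofuran, so the central stereochemical problem is only postponed. After the key step A3 still needs dithiane removal, reduction of lactone and acetal, and a cyclodehydration, several of them acidic, all with the fragile cis ring on board. The carbinol is formed as a mixture.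
- Comparison: the chosen plan offers instead that the fragile ring is made in the penultimate step and sees only one neutral operation afterwards.

**Alternative 3: Prins-type bicyclisation onto a styrene.** The disconnection cuts C4′–C5′ and C6′–O7′. Forward, a strong Lewis acid ionises the methoxymethyl ether on the C2′ oxygen of A8; the oxocarbenium carbon (C4′) adds to the styrene at C5′, and the benzylic cation at C6′ is captured by the silyl ether oxygen on C8′ with loss of silicon, giving the protected target A7.
- For it: both furofuran rings and two bonds form in one late step from a linear precursor. It is shorter than the present furofuran synthesis.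
- Against it: a stoichiometric Lewis acid meets the cis-2-aryl-dihydrobenzofuran, whose C2–O1 bond is a benzylic aryl ether. Two new stereocentres (C5′, C6′) and their relation to C1′ depend on the conformational preferences of a cationic cascade. Electron-rich arenes invite Friedel–Crafts side reactions. Three different protecting groups remain to be removed, one of them an aryl sulfonate.
- Comparison: the chosen plan is longer, but each furofuran stereocentre is set by a reaction with a well-understood model, and the risky step is stereospecific by mechanism.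

Key step: step 15

## Route

Abbreviations: TIPS = triisopropylsilyl, TBS = tert-butyldimethylsilyl.

Step 1
Reactants: 1 5-bromovanillin
Product: 2 3-bromo-5-methoxy-4-(triisopropylsilyloxy)benzaldehyde
Conditions: TIPSOTf, 2,6-lutidine, CH2Cl2, 0 °C to rt
Reagents that add atoms: triisopropylsilyl trifluoromethanesulfonate, CC(C)[Si](C(C)C)(C(C)C)OS(=O)(=O)C(F)(F)F
Why: O-silylation of a hindered, acidic phenol with a silyl triflate; the bulky silyl ether is orthogonal to the benzyl ethers and should stand up to enolates, borohydride and catalytic acid until fluoride removes it in step 10.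

Step 2
Reactants: 3 4-tert-butoxy-4-oxobutanoic acid (mono-tert-butyl succinate); 4 (S)-4-benzyl-1,3-oxazolidin-2-one
Product: 6 tert-butyl 4-[(S)-4-benzyl-2-oxo-1,3-oxazolidin-3-yl]-4-oxobutanoate, via mixed pivalic anhydride 5 (not isolated)
Conditions: t-BuCOCl, Et3N, THF, −20 °C; then 4, LiCl, rt
Reagents that add atoms: none
Why: N-acylation of an Evans oxazolidinone through a mixed anhydride; the oxazolidinone attacks the unhindered succinyl carbonyl of 5 and the tert-butyl ester is inert.

Step 3
Reactants: 6 tert-butyl 4-[(S)-4-benzyl-2-oxo-1,3-oxazolidin-3-yl]-4-oxobutanoate; 2 3-bromo-5-methoxy-4-(triisopropylsilyloxy)benzaldehyde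
Product: 8 tert-butyl (3S)-4-[(S)-4-benzyl-2-oxo-1,3-oxazolidin-3-yl]-3-[(S)-[3-bromo-5-methoxy-4-(triisopropylsilyloxy)phenyl](hydroxy)methyl]-4-oxobutanoate, via dibutylboron Z-enolate 7 (not isolated)
Conditions: Bu2BOTf, i-Pr2NEt, CH2Cl2, −78 to 0 °C; then 2, −78 to 0 °C; H2O2, MeOH, pH 7 buffer
Reagents that add atoms: none
Why: Evans syn aldol: only the imide is enolised, to the Z-enolate 7, and the chair transition state with one face shielded by the auxiliary's benzyl group sets the (3S) α-carbon (future C1′) and the (S) carbinol (future C2′) together; this syn relation is the one that later places the aryl group on the convex face of ring A.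

Step 4
Reactants: 8 syn aldol adduct
Product: 9 tert-butyl (3S)-4-[(S)-4-benzyl-2-oxo-1,3-oxazolidin-3-yl]-3-[(S)-[3-bromo-5-methoxy-4-(triisopropylsilyloxy)phenyl](tert-butyldimethylsilyloxy)methyl]-4-oxobutanoate
Conditions: TBSOTf, 2,6-lutidine, CH2Cl2, −78 to 0 °C
Reagents that add atoms: tert-butyldimethylsilyl trifluoromethanesulfonate, CC(C)(C)[Si](C)(C)OS(=O)(=O)C(F)(F)F
Why: Silyl ether formation; it blocks retro-aldol and lactonisation onto the ester and keeps this oxygen (the future O3′) masked until step 10; no stereocentre is touched.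

Step 5
Reactants: 9 silylated aldol adduct
Product: 11 (4R)-4-[(S)-[3-bromo-5-methoxy-4-(triisopropylsilyloxy)phenyl](tert-butyldimethylsilyloxy)methyl]dihydrofuran-2(3H)-one, via hydroxy ester 10 (not isolated)
Conditions: LiBH4, MeOH, THF, 0 °C; work-up; then p-TsOH·H2O (cat.), CH2Cl2, rt
Reagents that add atoms: none
Why: Reductive removal of the auxiliary (borohydride attacks the exocyclic imide carbonyl and leaves the tert-butyl ester), then acid-catalysed lactonisation of the γ-hydroxy tert-butyl ester 10; the benzylic silyl ether sits on the bromo-substituted ring, which stabilises a benzylic cation poorly, so it should survive the catalytic acid.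

Step 6
Reactants: 12 syringaldehyde
Product: 13 4-(benzyloxy)-3,5-dimethoxybenzaldehyde
Conditions: BnBr, K2CO3, DMF, rt
Reagents that add atoms: benzyl bromide, BrCc1ccccc1
Why: Williamson etherification; the benzyl ether survives fluoride, hydride, amide base and alkyllithium and leaves with the second benzyl ether in the last step.

Step 7
Reactants: 11 β-substituted butyrolactone; 13 4-(benzyloxy)-3,5-dimethoxybenzaldehyde
Product: 15 (3S,4R)-3-[[4-(benzyloxy)-3,5-dimethoxyphenyl](hydroxy)methyl]-4-[(S)-[3-bromo-5-methoxy-4-(triisopropylsilyloxy)phenyl](tert-butyldimethylsilyloxy)methyl]dihydrofuran-2(3H)-one as both carbinol epimers, via lithium enolate 14 (not isolated)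
Conditions: LiN(SiMe3)2, THF, −78 °C; then 13, −78 °C; AcOH, −78 °C
Reagents that add atoms: none
Why: Aldol addition of a lactone lithium enolate; the aldehyde enters trans to the bulky C4 substituent, which fixes C5′ relative to C1′; the new carbinol centre is not controlled and need not be, because step 9 passes through the benzylic cation.

Step 8
Reactants: 15 aldol lactone (both carbinol epimers)
Product: 16 (2R,3R)-2-[[4-(benzyloxy)-3,5-dimethoxyphenyl](hydroxy)methyl]-3-[(S)-[3-bromo-5-methoxy-4-(triisopropylsilyloxy)phenyl](tert-butyldimethylsilyloxy)methyl]butane-1,4-diol as both carbinol epimers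
Conditions: LiBH4, MeOH, THF, 0 °C to rt
Reagents that add atoms: none
Why: Borohydride reduction of the lactone to the 1,4-diol; silyl ethers, benzyl ether and aryl bromide are inert, and the low temperature keeps the β-hydroxy lactone from retro-aldol cleavage before it is reduced.

Step 9
Reactants: 16 triol (both carbinol epimers)
Product: 17 [(2S,3R,4R)-2-[4-(benzyloxy)-3,5-dimethoxyphenyl]-4-[(S)-[3-bromo-5-methoxy-4-(triisopropylsilyloxy)phenyl](tert-butyldimethylsilyloxy)methyl]tetrahydrofuran-3-yl]methanol
Conditions: camphorsulfonic acid (cat.), CH2Cl2, 0 °C to rt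
Reagents that add atoms: none
Why: Acid-catalysed cyclodehydration (SN1): the free benzylic alcohol ionises and the cation is captured by the C8′ hydroxyl in a five-membered closure (the C4′ hydroxyl could only give an oxetane), closing ring B; the aryl group should take the position trans to both ring neighbours, which sets C6′ as (S) from either epimer; the other benzylic oxygen is silylated and sits on the less ionisable ring.

Step 10
Reactants: 17 tetrahydrofuran alcohol
Product: 19 2-bromo-6-methoxy-4-[(1R,2S,5R,6S)-6-[4-(benzyloxy)-3,5-dimethoxyphenyl]-3,7-dioxabicyclo[3.3.0]octan-2-yl]phenol, via primary mesylate 18 (not isolated)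
Conditions: MsCl, Et3N, CH2Cl2, 0 °C; then Bu4NF, THF, 0 °C to rt; aq NH4Cl
Reagents that add atoms: none
Why: Sulfonylation of the only free hydroxyl, then fluoride removes both silyl groups; the liberated benzylic alkoxide displaces the primary mesylate (5-exo-tet Williamson closure of ring A), and because the C2′–O bond is never broken the (S) configuration from step 3 is kept; the same operation frees the phenol.

Step 11
Reactants: 20 vanillin
Product: 21 4-(benzyloxy)-3-methoxybenzaldehyde
Conditions: BnBr, K2CO3, DMF, rt
Reagents that add atoms: benzyl bromide, BrCc1ccccc1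
Why: Williamson etherification of the phenol.

Step 12
Reactants: 21 4-(benzyloxy)-3-methoxybenzaldehyde
Product: 22 racemic 1-[4-(benzyloxy)-3-methoxyphenyl]prop-2-en-1-ol
Conditions: CH2=CHMgBr, THF, −78 to 0 °C; aq NH4Cl
Reagents that add atoms: vinylmagnesium bromide, C=C[Mg]Br
Why: Grignard 1,2-addition to an aromatic aldehyde; the racemate is wanted because the next step resolves it.

Step 13
Reactants: 22 racemic 1-[4-(benzyloxy)-3-methoxyphenyl]prop-2-en-1-ol
Product: 23 (S)-[4-(benzyloxy)-3-methoxyphenyl][(R)-oxiran-2-yl]methanol (erythro)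
Conditions: Ti(OiPr)4 (0.2 equiv), L-(+)-diisopropyl tartrate (0.24 equiv), t-BuOOH (0.45 equiv), 4 Å sieves, CH2Cl2, −20 °C
Reagents that add atoms: tert-butyl hydroperoxide, CC(C)(C)OO
Why: Sharpless kinetic resolution of a secondary allylic alcohol: with L-(+)-tartrate the (R)-enantiomer of 22 (the counterpart of the (S)-alkyl vinyl carbinols, since aryl outranks vinyl) should be epoxidised much faster and erythro-selectively, giving the (1S,2R) epoxy alcohol; substoichiometric oxidant stops the reaction before the slow enantiomer reacts, and any stray stereoisomer becomes a separable diastereomer after step 14.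

Step 14
Reactants: 19 furofuran bromophenol; 23 erythro epoxy alcohol
Product: 24 (1R,2S,5R,6S)-2-[3-bromo-4-[(R)-[4-(benzyloxy)-3-methoxyphenyl][(R)-oxiran-2-yl]methoxy]-5-methoxyphenyl]-6-[4-(benzyloxy)-3,5-dimethoxyphenyl]-3,7-dioxabicyclo[3.3.0]octane (threo epoxy ether)
Conditions: PPh3, diisopropyl azodicarboxylate, toluene, 0 °C to rt
Reagents that add atoms: none
Why: Mitsunobu etherification: the ortho-bromophenol is acidic enough to be the pronucleophile and displaces the oxyphosphonium group by SN2 with inversion, (S) to (R), turning erythro into threo; the epoxide is not touched, and its inductive pull together with the nonpolar solvent works against ionisation of the electron-rich benzylic centre.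

Step 15
Reactants: 24 threo epoxy ether
Product: 26 [(2S,3S)-2-[4-(benzyloxy)-3-methoxyphenyl]-5-[(1R,2S,5R,6S)-6-[4-(benzyloxy)-3,5-dimethoxyphenyl]-3,7-dioxabicyclo[3.3.0]octan-2-yl]-7-methoxy-2,3-dihydro-1-benzofuran-3-yl]methanol, via aryllithium 25 (not isolated)
Conditions: t-BuLi (2.1 equiv), THF, −78 °C, then to 0 °C; aq NH4Cl
Reagents that add atoms: none
Why: Bromine–lithium exchange with the first equivalent of t-BuLi gives aryllithium 25, and the second equivalent destroys the tert-butyl bromide so that nothing can alkylate or re-brominate 25. The carbanion at C3a then attacks the internal epoxide carbon from the side opposite its C–O bond, forming C3–C3a and the five-membered ring and releasing the primary alkoxide, which work-up protonates. The closest known reaction type is the Parham cyclisation of ortho-lithiated aryl glycidyl ethers to 3-(hydroxymethyl)-2,3-dihydrobenzofurans. The ring closes in the 5-exo-tet mode, the breaking C–O bond lying outside the new ring. The one new stereocentre, C3, is set by inversion of the (R) epoxide carbon, so it is controlled by the substrate configuration fixed in step 13; C2 is a spectator, and threo therefore gives cis. The step needs three selectivities: exchange must beat deprotonation, which the absence of O–H groups and the low temperature should secure; closure at the internal carbon must beat 6-endo closure at the terminal carbon, which the short three-atom tether should secure, since only the internal carbon allows a collinear backside approach; and the epoxide must stay intact until attacked, which is why lithium is used without magnesium or other Lewis-acidic halide additives that would open it to a halohydrin.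

Step 16
Reactants: 26 bis-benzyl ether
Product: 27 (2S,3S)-2-(4-hydroxy-3-methoxyphenyl)-3-(hydroxymethyl)-7-methoxy-5-[(1R,2S,5R,6S)-6-(4-hydroxy-3,5-dimethoxyphenyl)-3,7-dioxabicyclo[3.3.0]octan-2-yl]-2,3-dihydro-1-benzofuran (CNP0126146.1)
Conditions: H2 (1 atm), palladium on carbon (Pd/C), EtOAc, rt, stopped after two equivalents of H2
Reagents that add atoms: none
Why: Hydrogenolysis of two aryl benzyl ethers, which should be much faster than cleavage of the ring benzylic C–O bonds; the neutral, non-protic medium avoids acid-induced epimerisation of the cis ring once the phenols are free.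

## Compound list

1 | 5-bromovanillin | COc1cc(C=O)cc(Br)c1O | starting material
2 | 3-bromo-5-methoxy-4-(triisopropylsilyloxy)benzaldehyde | COc1cc(C=O)cc(Br)c1O[Si](C(C)C)(C(C)C)C(C)C | intermediate
3 | 4-tert-butoxy-4-oxobutanoic acid | CC(C)(C)OC(=O)CCC(=O)O | starting material
4 | (S)-4-benzyl-1,3-oxazolidin-2-one | O=C1N[C@@H](Cc2ccccc2)CO1 | starting material
5 | mixed anhydride of 3 and pivalic acid | CC(C)(C)OC(=O)CCC(=O)OC(=O)C(C)(C)C | intermediate (not isolated)
6 | tert-butyl 4-[(S)-4-benzyl-2-oxo-1,3-oxazolidin-3-yl]-4-oxobutanoate | CC(C)(C)OC(=O)CCC(=O)N1C(=O)OC[C@@H]1Cc1ccccc1 | intermediate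
7 | dibutylboron Z-enolate of 6 | CC(C)(C)OC(=O)C/C=C(\OB(CCCC)CCCC)N1C(=O)OC[C@@H]1Cc1ccccc1 | intermediate (not isolated)
8 | syn aldol adduct, tert-butyl (3S)-4-[(S)-4-benzyl-2-oxo-1,3-oxazolidin-3-yl]-3-[(S)-[3-bromo-5-methoxy-4-(triisopropylsilyloxy)phenyl](hydroxy)methyl]-4-oxobutanoate | CC(C)(C)OC(=O)C[C@@H]([C@H](O)c1cc(OC)c(O[Si](C(C)C)(C(C)C)C(C)C)c(Br)c1)C(=O)N1C(=O)OC[C@@H]1Cc1ccccc1 | intermediate
9 | TBS ether of 8 | CC(C)(C)OC(=O)C[C@@H]([C@H](O[Si](C)(C)C(C)(C)C)c1cc(OC)c(O[Si](C(C)C)(C(C)C)C(C)C)c(Br)c1)C(=O)N1C(=O)OC[C@@H]1Cc1ccccc1 | intermediate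
10 | tert-butyl (3R)-3-[(S)-[3-bromo-5-methoxy-4-(triisopropylsilyloxy)phenyl](tert-butyldimethylsilyloxy)methyl]-4-hydroxybutanoate | CC(C)(C)OC(=O)C[C@@H]([C@H](O[Si](C)(C)C(C)(C)C)c1cc(OC)c(O[Si](C(C)C)(C(C)C)C(C)C)c(Br)c1)CO | intermediate (not isolated)
11 | (4R)-4-[(S)-[3-bromo-5-methoxy-4-(triisopropylsilyloxy)phenyl](tert-butyldimethylsilyloxy)methyl]dihydrofuran-2(3H)-one | O=C1C[C@@H]([C@H](O[Si](C)(C)C(C)(C)C)c2cc(OC)c(O[Si](C(C)C)(C(C)C)C(C)C)c(Br)c2)CO1 | intermediate
12 | syringaldehyde | COc1cc(C=O)cc(OC)c1O | starting material
13 | 4-(benzyloxy)-3,5-dimethoxybenzaldehyde | COc1cc(C=O)cc(OC)c1OCc1ccccc1 | intermediate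
14 | lithium enolate of 11 | [Li]OC1=C[C@@H]([C@H](O[Si](C)(C)C(C)(C)C)c2cc(OC)c(O[Si](C(C)C)(C(C)C)C(C)C)c(Br)c2)CO1 | intermediate (not isolated)
15 | (3S,4R)-3-[[4-(benzyloxy)-3,5-dimethoxyphenyl](hydroxy)methyl]-4-[(S)-[3-bromo-5-methoxy-4-(triisopropylsilyloxy)phenyl](tert-butyldimethylsilyloxy)methyl]dihydrofuran-2(3H)-one, both epimers at the new carbinol carbon | O=C1[C@H](C(O)c2cc(OC)c(OCc3ccccc3)c(OC)c2)[C@@H]([C@H](O[Si](C)(C)C(C)(C)C)c2cc(OC)c(O[Si](C(C)C)(C(C)C)C(C)C)c(Br)c2)CO1 | intermediate
16 | (2R,3R)-2-[[4-(benzyloxy)-3,5-dimethoxyphenyl](hydroxy)methyl]-3-[(S)-[3-bromo-5-methoxy-4-(triisopropylsilyloxy)phenyl](tert-butyldimethylsilyloxy)methyl]butane-1,4-diol, both epimers at the free carbinol carbon | OC[C@H](C(O)c1cc(OC)c(OCc2ccccc2)c(OC)c1)[C@@H]([C@H](O[Si](C)(C)C(C)(C)C)c1cc(OC)c(O[Si](C(C)C)(C(C)C)C(C)C)c(Br)c1)CO | intermediate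
17 | [(2S,3R,4R)-2-[4-(benzyloxy)-3,5-dimethoxyphenyl]-4-[(S)-[3-bromo-5-methoxy-4-(triisopropylsilyloxy)phenyl](tert-butyldimethylsilyloxy)methyl]tetrahydrofuran-3-yl]methanol | OC[C@@H]1[C@@H](c2cc(OC)c(OCc3ccccc3)c(OC)c2)OC[C@@H]1[C@H](O[Si](C)(C)C(C)(C)C)c1cc(OC)c(O[Si](C(C)C)(C(C)C)C(C)C)c(Br)c1 | intermediate
18 | methanesulfonate of 17 | CS(=O)(=O)OC[C@@H]1[C@@H](c2cc(OC)c(OCc3ccccc3)c(OC)c2)OC[C@@H]1[C@H](O[Si](C)(C)C(C)(C)C)c1cc(OC)c(O[Si](C(C)C)(C(C)C)C(C)C)c(Br)c1 | intermediate (not isolated)
19 | 2-bromo-6-methoxy-4-[(1R,2S,5R,6S)-6-[4-(benzyloxy)-3,5-dimethoxyphenyl]-3,7-dioxabicyclo[3.3.0]octan-2-yl]phenol | COc1cc([C@H]2OC[C@H]3[C@@H]2CO[C@@H]3c2cc(OC)c(OCc4ccccc4)c(OC)c2)cc(Br)c1O | intermediate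
20 | vanillin | COc1cc(C=O)ccc1O | starting material
21 | 4-(benzyloxy)-3-methoxybenzaldehyde | COc1cc(C=O)ccc1OCc1ccccc1 | intermediate
22 | racemic 1-[4-(benzyloxy)-3-methoxyphenyl]prop-2-en-1-ol | COc1cc(C(O)C=C)ccc1OCc1ccccc1 | intermediate
23 | (S)-[4-(benzyloxy)-3-methoxyphenyl][(R)-oxiran-2-yl]methanol | COc1cc([C@H](O)[C@H]2CO2)ccc1OCc1ccccc1 | intermediate
24 | threo epoxy ether, (1R,2S,5R,6S)-2-[3-bromo-4-[(R)-[4-(benzyloxy)-3-methoxyphenyl][(R)-oxiran-2-yl]methoxy]-5-methoxyphenyl]-6-[4-(benzyloxy)-3,5-dimethoxyphenyl]-3,7-dioxabicyclo[3.3.0]octane | COc1cc([C@@H](Oc2c(OC)cc([C@H]3OC[C@H]4[C@@H]3CO[C@@H]4c3cc(OC)c(OCc5ccccc5)c(OC)c3)cc2Br)[C@H]2CO2)ccc1OCc1ccccc1 | intermediate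
25 | aryllithium from 24 (lithium in place of bromine) | COc1cc([C@@H](Oc2c(OC)cc([C@H]3OC[C@H]4[C@@H]3CO[C@@H]4c3cc(OC)c(OCc5ccccc5)c(OC)c3)cc2[Li])[C@H]2CO2)ccc1OCc1ccccc1 | intermediate (not isolated)
26 | bis-benzyl ether of the target | COc1cc([C@H]2Oc3c(OC)cc([C@H]4OC[C@H]5[C@@H]4CO[C@@H]5c4cc(OC)c(OCc6ccccc6)c(OC)c4)cc3[C@H]2CO)ccc1OCc1ccccc1 | intermediate
27 | CNP0126146.1 | COc1cc([C@H]2Oc3c(OC)cc([C@H]4OC[C@H]5[C@@H]4CO[C@@H]5c4cc(OC)c(O)c(OC)c4)cc3[C@H]2CO)ccc1O | target

## Step count and least certain steps

Total: 16 steps. Longest linear sequence: 11 steps (steps 2, 3, 4, 5, 7, 8, 9, 10, 14, 15, 16). The epoxy alcohol arm (steps 11–13) and the two aldehyde protections (steps 1 and 6) are side branches.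

**Step 15 (key step).** The most likely failure is proton transfer outrunning ring closure. The C2–H is benzylic and α to oxygen, so the aryllithium can be quenched internally, after which the epoxide opens by β-elimination. The threo geometry forces the aryl group and the developing CH2O arm onto one face, which slows the 5-exo closure and gives this path, and closure at the terminal carbon, more time.
Fallback, from 19 back to 26, forming C2–C3 instead:
- Mitsunobu etherification of 19 with commercial 4-(benzyloxy)-3-methoxybenzyl alcohol gives the benzyl aryl ether F1.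
- Palladium-catalysed coupling of the aryl bromide with BrZnCH2CO2t-Bu (Pd(dba)2, QPhos) gives the tert-butyl arylacetate F2.
- Diazo transfer (p-acetamidobenzenesulfonyl azide, DBU) gives the aryldiazoacetate F3.
- A chiral dirhodium tetracarboxylate such as Rh2(R-PTTL)4, or its enantiomer as the sense of induction requires, inserts the carbenoid into the ether O–CH2Ar bond and gives the cis 2-aryl-2,3-dihydrobenzofuran-3-carboxylate F4.
- LiAlH4 at low temperature reduces F4 to 26.
The weakness of this fallback is that cis fidelity then rests on the catalyst and on reducing the ester before it epimerises.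

**Step 14 (Mitsunobu).** The most likely failure is partial loss of stereochemical fidelity: the oxyphosphonium salt of a para-alkoxybenzylic alcohol can ionise, which leaks erythro ether into the product. It is separable, but costs material. Slow coupling of the doubly ortho-substituted phenol is the second concern.
Fallback, from 20 back to 24, with an electron-poor spectator group during the substitution:
- Vanillin is acylated (t-BuCOCl, Et3N) to the pivalate F5.
- CH2=CHMgBr at −78 °C gives the racemic allylic alcohol F6.
- The same kinetic resolution as step 13 gives the erythro epoxy alcohol F7.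
- Mitsunobu coupling with 19 gives the threo ether pivalate F8, whose benzylic centre is much less prone to ionise.
- K2CO3 in MeOH frees the phenol F9, and BnBr with K2CO3 returns 24.

**Step 13 (kinetic resolution).** The most likely failure is slow epoxidation of the monosubstituted vinyl group with too small a rate difference between the enantiomers, giving low enantiomeric purity. Titanium-promoted opening of the electron-rich epoxy alcohol during the long reaction is the second concern.
Fallback, from 22 back to 23:
- Lipase resolution (Candida antarctica lipase B, vinyl acetate) acylates the (R)-enantiomer to the acetate F10, which is separated from the untouched (S)-alcohol.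
- Methanolysis (K2CO3, MeOH) gives the (R)-allylic alcohol F11.
- F11 is epoxidised to completion with Ti(OiPr)4, L-(+)-diisopropyl tartrate and t-BuOOH in the matched sense, giving 23.

**Step 9 (ring B closure).** The 4-benzyloxy group is twisted out of conjugation by its two methoxy neighbours, so ionisation may be sluggish. Forcing the acid risks loss of the benzylic silyl ether, and then closure through the wrong oxygen or Friedel–Crafts attack of the cation on the other ring. Incomplete control at C6′ is the other risk.
Fallback, from 15 back to 18, closing ring B stereospecifically: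
- Dess–Martin oxidation of 15 gives the β-keto lactone F12.
- Chelation-controlled reduction with Zn(BH4)2 gives the single syn (S)-carbinol F13.
- LiBH4 gives the triol F14 as one isomer.
- MsCl in pyridine gives the bis-mesylate F15, in which the benzylic hydroxyl displaces the C8′ sulfonate with retention at C6′, arriving at 18.

**Step 16 (hydrogenolysis).** The most likely failure is over-reduction. The C2–O1 bond is itself a benzyl aryl ether and the furofuran has two benzylic C–O bonds. Traces of acid on the catalyst could also epimerise the cis ring once the phenols are free.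
Fallback, from 26 to 27 without hydrogen: BCl3 with pentamethylbenzene as cation scavenger in CH2Cl2 at −78 °C, quenched cold. This removes aryl benzyl ethers by a Lewis-acid mechanism and makes no new intermediate, but it carries its own acid risk to the benzylic ethers, so contact time must be short.

## Further compounds

F1 | step 15 | benzyl aryl ether from 19 and 4-(benzyloxy)-3-methoxybenzyl alcohol | COc1cc(COc2c(OC)cc([C@H]3OC[C@H]4[C@@H]3CO[C@@H]4c3cc(OC)c(OCc5ccccc5)c(OC)c3)cc2Br)ccc1OCc1ccccc1
F2 | step 15 | tert-butyl arylacetate (CH2CO2t-Bu in place of bromine in F1) | COc1cc(COc2c(OC)cc([C@H]3OC[C@H]4[C@@H]3CO[C@@H]4c3cc(OC)c(OCc5ccccc5)c(OC)c3)cc2CC(=O)OC(C)(C)C)ccc1OCc1ccccc1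
F3 | step 15 | tert-butyl aryldiazoacetate from F2 | COc1cc(COc2c(OC)cc([C@H]3OC[C@H]4[C@@H]3CO[C@@H]4c3cc(OC)c(OCc5ccccc5)c(OC)c3)cc2C(=[N+]=[N-])C(=O)OC(C)(C)C)ccc1OCc1ccccc1
F4 | step 15 | cis tert-butyl 2-aryl-2,3-dihydrobenzofuran-3-carboxylate (same spatial arrangement at C2 and C3 as 26) | COc1cc([C@H]2Oc3c(OC)cc([C@H]4OC[C@H]5[C@@H]4CO[C@@H]5c4cc(OC)c(OCc6ccccc6)c(OC)c4)cc3[C@H]2C(=O)OC(C)(C)C)ccc1OCc1ccccc1
F5 | step 14 | 4-formyl-2-methoxyphenyl pivalate | COc1cc(C=O)ccc1OC(=O)C(C)(C)C
F6 | step 14 | racemic 4-(1-hydroxyprop-2-en-1-yl)-2-methoxyphenyl pivalate | COc1cc(C(O)C=C)ccc1OC(=O)C(C)(C)C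
F7 | step 14 | 4-[(S)-hydroxy[(R)-oxiran-2-yl]methyl]-2-methoxyphenyl pivalate | COc1cc([C@H](O)[C@H]2CO2)ccc1OC(=O)C(C)(C)C
F8 | step 14 | threo epoxy ether with pivalate in place of the guaiacyl benzyl ether of 24 | COc1cc([C@@H](Oc2c(OC)cc([C@H]3OC[C@H]4[C@@H]3CO[C@@H]4c3cc(OC)c(OCc5ccccc5)c(OC)c3)cc2Br)[C@H]2CO2)ccc1OC(=O)C(C)(C)C
F9 | step 14 | threo epoxy ether with free guaiacyl phenol | COc1cc([C@@H](Oc2c(OC)cc([C@H]3OC[C@H]4[C@@H]3CO[C@@H]4c3cc(OC)c(OCc5ccccc5)c(OC)c3)cc2Br)[C@H]2CO2)ccc1O
F10 | step 13 | (R)-1-[4-(benzyloxy)-3-methoxyphenyl]prop-2-en-1-yl acetate | COc1cc([C@H](OC(C)=O)C=C)ccc1OCc1ccccc1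
F11 | step 13 | (R)-1-[4-(benzyloxy)-3-methoxyphenyl]prop-2-en-1-ol | COc1cc([C@H](O)C=C)ccc1OCc1ccccc1
F12 | step 9 | β-keto lactone from 15 (aroyl in place of the carbinol) | O=C1[C@H](C(=O)c2cc(OC)c(OCc3ccccc3)c(OC)c2)[C@@H]([C@H](O[Si](C)(C)C(C)(C)C)c2cc(OC)c(O[Si](C(C)C)(C(C)C)C(C)C)c(Br)c2)CO1
F13 | step 9 | syn aldol lactone, the single (S)-carbinol epimer of 15 | O=C1[C@H]([C@H](O)c2cc(OC)c(OCc3ccccc3)c(OC)c2)[C@@H]([C@H](O[Si](C)(C)C(C)(C)C)c2cc(OC)c(O[Si](C(C)C)(C(C)C)C(C)C)c(Br)c2)CO1
F14 | step 9 | triol, the single (S)-carbinol epimer of 16 | OC[C@H]([C@H](O)c1cc(OC)c(OCc2ccccc2)c(OC)c1)[C@@H]([C@H](O[Si](C)(C)C(C)(C)C)c1cc(OC)c(O[Si](C(C)C)(C(C)C)C(C)C)c(Br)c1)CO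
F15 | step 9 | bis-mesylate of F14 at both primary hydroxyls | CS(=O)(=O)OC[C@H]([C@H](O)c1cc(OC)c(OCc2ccccc2)c(OC)c1)[C@@H]([C@H](O[Si](C)(C)C(C)(C)C)c1cc(OC)c(O[Si](C(C)C)(C(C)C)C(C)C)c(Br)c1)COS(C)(=O)=O
F0 | step 16 | none | none
A1 | alternative 1 | (+)-medioresinol | COc1cc([C@H]2OC[C@H]3[C@@H]2CO[C@@H]3c2cc(OC)c(O)c(OC)c2)ccc1O
A2 | alternative 1 | (2R,3R)-2-(4-hydroxy-3-methoxybenzyl)-3-(4-hydroxy-3,5-dimethoxybenzyl)butane-1,4-diol | OC[C@H](Cc1cc(OC)c(O)c(OC)c1)[C@H](CO)Cc1ccc(O)c(OC)c1
A3 | alternative 2 | trans,trans-disubstituted menthyloxy lactone carrying all carbons of the target | O=C1O[C@@H](O[C@@H]2C[C@H](C)CC[C@H]2C(C)C)[C@H](C2(SCCCS2)c2cc(OC)c(OCc3ccccc3)c(OC)c2)[C@H]1[C@H](O)c1cc(OC)c2O[C@H](c3ccc(OCc4ccccc4)c(OC)c3)[C@H](CO[Si](C)(C)C(C)(C)C)c2c1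
A4 | alternative 2 | cis-dihydrobenzofuran-5-carbaldehyde with benzyl and TBS protection | O=Cc1cc(OC)c2O[C@H](c3ccc(OCc4ccccc4)c(OC)c3)[C@H](CO[Si](C)(C)C(C)(C)C)c2c1
A5 | alternative 2 | (5R)-5-menthyloxyfuran-2(5H)-one | O=C1O[C@@H](O[C@@H]2C[C@H](C)CC[C@H]2C(C)C)C=C1
A6 | alternative 2 | 2-[4-(benzyloxy)-3,5-dimethoxyphenyl]-1,3-dithiane | COc1cc(C2SCCCS2)cc(OC)c1OCc1ccccc1
A7 | alternative 3 | target protected as aryl mesylate, benzyl ether and TBS ether | COc1cc([C@H]2Oc3c(OC)cc([C@H]4OC[C@H]5[C@@H]4CO[C@@H]5c4cc(OC)c(OCc6ccccc6)c(OC)c4)cc3[C@H]2CO[Si](C)(C)C(C)(C)C)ccc1OS(C)(=O)=O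
A8 | alternative 3 | styrene precursor with methoxymethyl ether on the C2′ oxygen and triethylsilyl ether on the C8′ oxygen | COc1cc([C@H]2Oc3c(OC)cc([C@@H](OCOC)[C@@H](CO[Si](CC)(CC)CC)/C=C/c4cc(OC)c(OCc5ccccc5)c(OC)c4)cc3[C@H]2CO[Si](C)(C)C(C)(C)C)ccc1OS(C)(=O)=O
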